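## The problem

Compound 21 is an achiral diaryl ether. Ring A is a benzoic acid (CO2H on C1) with a phenolic OH on C2, a 3-methylbut-2-enyl (prenyl) group on C3 and the ether oxygen on C6; ring B is bound through O1′ and carries OH on C2′, CH3 on C4′ and CH2OH on C6′. Ring A therefore has four different substituents on four neighbouring carbons, a pattern that substitution chemistry of a simple benzoate does not give. The ether bond C6–O1′ is flanked by three ortho substituents (CO2H on C1, O on C2′, CH2O on C6′), the worst case for copper-mediated or addition–elimination ether synthesis. There is no stereocentre, so the difficulty lies in connectivity and functional-group tolerance: the ortho-prenylphenol closes to a chroman under acid, the alkene rules out hydrogenolysis, and a 2,6-dioxygenated benzoic acid is hindered and loses CO2 easily. The feature that opens the structure is the row C6(O-aryl)–C1(CO2H)–C2(O) of ring A: an oxygen nucleophile on C6 and a carbon electrophile on C1, with an oxygen on the next carbon C2, is exactly what addition across a 3-oxygenated benzyne (triple bond C1–C6) delivers. Two further features help: O1′ of ring B has both ortho positions and the para position occupied, so it can meet an aryne only at oxygen; and the prenyl group on C3 is ortho to O2, whose other ortho position C1 is taken, so a [3,3] shift from O2 can place it only on C3.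

## Retrosynthesis

**21 from 20.** The last operation cuts only O–Si and O–CH2–O bonds. In 20 the acid is a 2-(trimethylsilyl)ethoxymethyl (SEM) ester, O2′ an SEM ether and the benzylic oxygen a tert-butyldimethylsilyl ether, so one fluoride treatment frees all three. Acetal or tert-butyl protection would need acid beside the ortho-prenylphenol, and benzyl groups would need hydrogen beside the alkene.

**20 from 19.** The C3–CH2 bond is cut and the five-carbon unit is put back on O2 as a 1,1-dimethylallyl ether (aromatic Claisen rearrangement in the forward direction). This is preferred to metalation/prenylation or C-alkylation of a phenol because O2 must be etherified anyway to steer the aryne. Letting that ether be the prenyl source removes a protecting group, and ring A needs no carbon substituent before the coupling. The forward reaction must deliver to C3 only; C1 is blocked by the ester.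

**19 from 8, 14 and 15.** The bonds C6–O1′ and C1–CO2 are cut together. Forward, fluoride turns the ortho-silylaryl triflate 8 into aryne 17; potassium phenoxide 16 (from phenol 14) adds to C6, the aryl anion on C1 takes up carbon dioxide 15, and carboxylate 18 is alkylated in the same flask. Cutting only the ether bond (Alternative 1) leaves a fully substituted halobenzoate to be made and a hindered coupling to be forced. Here the precursors are a resorcinol monoether, a phenol and CO2, and the reaction must control only the side of addition, which the C2 oxygen does.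

**8 from 1 and 6.** Compound 8 comes from alkyne 7 by semihydrogenation, 7 from phenol 5 and the tertiary propargylic chloride 6, and 5 from 2-bromoresorcinol 1 by silylation, bromine–lithium exchange and retro-Brook shift (via 2, 3, 4). Because 1 is symmetric and only one silyl group can migrate to carbon, the two oxygens are differentiated without selective protection, and no regiochemical question arises in ring A.

**14 from 9.** Phenol 14 comes from diol 13 by silylation of the primary alcohol, 13 from aldehyde 12 by reduction, 12 from catechol aldehyde 11 by O3-selective alkylation of its dianion, 11 from methyl ether 10, and 10 from creosol 9 by ortho-formylation at its only free ortho position.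

## Roads not taken

Alternative 1: Cut only the ether bond C6–O1′ and join phenol 14 to methyl 6-bromo-2-(methoxymethoxy)-3-(3-methylbut-2-en-1-yl)benzoate A1 by Ullmann coupling (copper catalyst, base, about 100 °C or above) to give ether A2. This is the route most would draw first. The nucleophilic oxygen is di-ortho-substituted, and the electrophilic carbon sits beside an ester that two ortho groups twist out of conjugation, so neither oxidative addition nor addition–elimination is favoured. A1 itself is a 1,2,3,4-tetrasubstituted arene that needs several directed metalations on a resorcinol whose two oxygens must first be told apart. A2 would still need acid for the acetal and a forcing saponification of a 2,6-disubstituted benzoate. The chosen plan makes C6–O and C1–C in one step near 0 °C and needs no differentiation of ring A oxygens.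

Alternative 2: Form the ester between the ring A acid and the ring B benzylic alcohol first (benzyl ester A3, with fluorine on C6), close the eight-membered lactone A4 by intramolecular displacement of fluoride by O1′, and hydrolyse the lactone at the end. The tether makes the ether formation intramolecular, but A3 is an ortho-hydroxybenzyl ester. The basic conditions needed for the displacement expel the benzoate and give an ortho-quinone methide. In addition, the ring closure is eight-membered at a weakly activated C–F bond. It also needs the same fully substituted ring A as Alternative 1 and is longer.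

Alternative 3: Build ring A from open-chain pieces by a Diels–Alder reaction of aryloxy-ynoate A5 with silyl ketene acetal diene A6, followed by loss of methanol to give salicylate A7. The regiochemistry is right on paper (the diene terminus bonds to the carbon bearing O-aryl, the acetal carbon to the carbon bearing the ester). However, the oxygen on the β-carbon of A5 lowers its dienophilicity at the carbon that must accept the nucleophilic diene terminus. Making an aryl ynol ether from the di-ortho-substituted phenol is itself unprecedented in ease, A6 is hydrolytically labile, and A7 still needs hydrolysis of a hindered methyl ester. The step count is higher and the precedent is weaker than for aryne addition.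

Key step: step 9

Remark on the chemistry: the target has no stereocentre and its only alkene is trisubstituted with two identical methyl groups, so no stereocontrol is required.

## Route

Step 1
Reactants: 1 2-bromobenzene-1,3-diol (2-bromoresorcinol)
Product: 5 3-hydroxy-2-(trimethylsilyl)phenyl trifluoromethanesulfonate, via bis(silyl) ether 2 (not isolated), via lithium phenoxide 3 (not isolated), via O-silyl triflate 4 (not isolated)
Conditions: HMDS, THF, reflux, then evaporation; n-BuLi, THF, −78 °C; Tf2O, −78 to 0 °C; then HCl (1 M aq.), THF, 0 °C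
Reagents that add atoms: hexamethyldisilazane, C[Si](C)(C)N[Si](C)(C)C; trifluoromethanesulfonic anhydride, FC(F)(F)S(=O)(=O)OS(=O)(=O)C(F)(F)F
Why: O-silylation, bromine–lithium exchange and 1,3-retro-Brook rearrangement move one silyl group from oxygen to C2; only one silyl group can migrate to the single carbanion, so the symmetric diol is differentiated without selective protection, the lithium phenoxide 3 is triflated in the same flask and the remaining O–Si bond is hydrolysed on work-up.

Step 2
Reactants: 5 3-hydroxy-2-(trimethylsilyl)phenyl trifluoromethanesulfonate; 6 3-chloro-3-methylbut-1-yne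
Product: 7 3-[(2-methylbut-3-yn-2-yl)oxy]-2-(trimethylsilyl)phenyl trifluoromethanesulfonate
Conditions: CuCl2·2H2O (cat.), DBU, MeCN, 0 °C
Reagents that add atoms: none
Why: Copper-catalysed propargylic etherification of a phenol with a tertiary propargylic chloride (copper acetylide, SN1-like substitution), a standard entry to aryl 1,1-dimethylpropargyl ethers that works best with electron-poor phenols; DBU is not silaphilic, so the C–Si and S–O bonds should survive.

Step 3
Reactants: 7 3-[(2-methylbut-3-yn-2-yl)oxy]-2-(trimethylsilyl)phenyl trifluoromethanesulfonate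
Product: 8 3-[(2-methylbut-3-en-2-yl)oxy]-2-(trimethylsilyl)phenyl trifluoromethanesulfonate
Conditions: H2 (1 atm), Pd/CaCO3 poisoned with Pb(OAc)2, quinoline, EtOAc, rt
Reagents that add atoms: none
Why: Lindlar semihydrogenation of the terminal alkyne; the aryl triflate and aryl silane are inert and no other unsaturation competes.

Step 4
Reactants: 9 2-methoxy-4-methylphenol (creosol)
Product: 10 2-hydroxy-3-methoxy-5-methylbenzaldehyde
Conditions: MgCl2, Et3N, (CH2O)n, MeCN, reflux
Reagents that add atoms: formaldehyde (as paraformaldehyde), C=O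
Why: Magnesium-phenoxide-directed ortho-formylation (Casnati–Skattebøl reaction); C6 is the only free ortho position of the phenol, so the regiochemistry is fixed.

Step 5
Reactants: 10 2-hydroxy-3-methoxy-5-methylbenzaldehyde
Product: 11 2,3-dihydroxy-5-methylbenzaldehyde
Conditions: BBr3, CH2Cl2, −78 °C to rt; then H2O
Reagents that add atoms: none
Why: Lewis-acid cleavage of the aryl methyl ether with BBr3, the usual way from ortho-vanillin-type aldehydes to 2,3-dihydroxybenzaldehydes.

Step 6
Reactants: 11 2,3-dihydroxy-5-methylbenzaldehyde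
Product: 12 2-hydroxy-5-methyl-3-{[2-(trimethylsilyl)ethoxy]methoxy}benzaldehyde
Conditions: NaH (2.2 equiv), THF/DMF, 0 °C; then SEMCl (1.0 equiv), 0 °C; aq. NH4Cl
Reagents that add atoms: 2-(trimethylsilyl)ethoxymethyl chloride (SEMCl), C[Si](C)(C)CCOCCl
Why: In the dianion the O2 oxide is conjugated with and chelated to the aldehyde, so the more basic O3 oxide takes the single equivalent of SEMCl (regioselective Williamson-type O-alkylation, as known for 2,3-dihydroxybenzaldehyde).

Step 7
Reactants: 12 2-hydroxy-5-methyl-3-{[2-(trimethylsilyl)ethoxy]methoxy}benzaldehyde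
Product: 13 2-(hydroxymethyl)-4-methyl-6-{[2-(trimethylsilyl)ethoxy]methoxy}phenol
Conditions: NaBH4, MeOH, 0 °C
Reagents that add atoms: none
Why: Borohydride reduction of the aldehyde; phenol and acetal are untouched.

Step 8
Reactants: 13 2-(hydroxymethyl)-4-methyl-6-{[2-(trimethylsilyl)ethoxy]methoxy}phenol
Product: 14 2-({[tert-butyl(dimethyl)silyl]oxy}methyl)-4-methyl-6-{[2-(trimethylsilyl)ethoxy]methoxy}phenol
Conditions: TBSCl (1.05 equiv), imidazole, CH2Cl2, 0 °C
Reagents that add atoms: tert-butyldimethylsilyl chloride (TBSCl), CC(C)(C)[Si](C)(C)Cl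
Why: Selective silylation of the primary benzylic alcohol beside a hindered, hydrogen-bonded phenol, as is routine for salicyl alcohols.

Step 9
Reactants: 8 3-[(2-methylbut-3-en-2-yl)oxy]-2-(trimethylsilyl)phenyl trifluoromethanesulfonate; 14 2-({[tert-butyl(dimethyl)silyl]oxy}methyl)-4-methyl-6-{[2-(trimethylsilyl)ethoxy]methoxy}phenol; 15 carbon dioxide
Product: 19 [2-(trimethylsilyl)ethoxy]methyl 2-[2-({[tert-butyl(dimethyl)silyl]oxy}methyl)-4-methyl-6-{[2-(trimethylsilyl)ethoxy]methoxy}phenoxy]-6-[(2-methylbut-3-en-2-yl)oxy]benzoate, via potassium phenoxide 16 (not isolated), via aryne 17 (not isolated), via potassium carboxylate 18 (not isolated)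
Conditions: 14, KH, THF, 0 °C; then CO2 (1 atm), KF, 18-crown-6, slow addition of 8, 0 °C to rt; then SEMCl, rt
Reagents that add atoms: 2-(trimethylsilyl)ethoxymethyl chloride (SEMCl), C[Si](C)(C)CCOCCl
Why: Proposed new method: fluoride attack on silicon in 8 expels triflate and gives the 3-alkoxybenzyne 17; its C–O bond beside the triple bond withdraws electron density in the σ plane and distorts the aryne so that the carbon meta to oxygen is the flatter, more electrophilic terminus, so phenoxide 16 adds there and the in-plane aryl anion appears between the two oxygens, where CO2 (in large excess) captures it to give carboxylate 18, which SEMCl alkylates in the same flask. The closest known reaction types are the fluoride-mediated O-arylation of phenols with ortho-silylaryl triflates and the three-component couplings in which an amine or chloride adds to an aryne and CO2 takes up the aryl anion; what is new is the pairing of a phenoxide with CO2. The reasoning is that addition of a di-ortho-substituted phenoxide to CO2 is reversible and unfavourable whereas carboxylation of the aryl anion is irreversible, so free phenoxide should be the species that meets the aryne. No ring is closed and no stereocentre is formed. Three selectivities are needed: the site of addition (set by the alkoxy group beside the triple bond and reinforced by its bulky tertiary carbon, which shields the adjacent aryne carbon), O- against C-arylation (both ortho positions and the para position of 16 are substituted), and carboxylation against protonation (16 is preformed with KH, the solvent is THF and no proton donor is present). Immediate esterification keeps a free acid from ionising the neighbouring tertiary allylic ether and prevents decarboxylative ipso-substitution in the next step; KF with 18-crown-6 at this temperature should leave the alkyl silyl ether and the SEM groups intact.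

Step 10
Reactants: 19 [2-(trimethylsilyl)ethoxy]methyl 2-[2-({[tert-butyl(dimethyl)silyl]oxy}methyl)-4-methyl-6-{[2-(trimethylsilyl)ethoxy]methoxy}phenoxy]-6-[(2-methylbut-3-en-2-yl)oxy]benzoate
Product: 20 [2-(trimethylsilyl)ethoxy]methyl 6-[2-({[tert-butyl(dimethyl)silyl]oxy}methyl)-4-methyl-6-{[2-(trimethylsilyl)ethoxy]methoxy}phenoxy]-2-hydroxy-3-(3-methylbut-2-en-1-yl)benzoate
Conditions: PhMe, 120 °C, sealed tube
Reagents that add atoms: none
Why: Aromatic Claisen rearrangement ([3,3]) of the aryl 1,1-dimethylallyl ether, which inverts the allyl unit and so delivers a 3-methylbut-2-enyl group to carbon; the ortho carbon bearing the ester cannot re-aromatise and migration there is reversible, so only C3 gives product, and the neutral medium avoids chroman formation.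

Step 11
Reactants: 20 [2-(trimethylsilyl)ethoxy]methyl 6-[2-({[tert-butyl(dimethyl)silyl]oxy}methyl)-4-methyl-6-{[2-(trimethylsilyl)ethoxy]methoxy}phenoxy]-2-hydroxy-3-(3-methylbut-2-en-1-yl)benzoate
Product: 21 2-hydroxy-6-[2-hydroxy-6-(hydroxymethyl)-4-methylphenoxy]-3-(3-methylbut-2-en-1-yl)benzoic acid
Conditions: TBAF (excess), ethane-1,2-diamine, THF, 60 °C; then aq. citric acid (pH 4)
Reagents that add atoms: none
Why: Fluoride cleaves the silyl ether and fragments both SEM groups (ester and aryl ether) to ethene and formaldehyde, which the diamine traps; no acid stronger than the work-up buffer touches the ortho-prenylphenol, so cyclisation to a chroman is avoided.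

## Compound list

1 | 2-bromobenzene-1,3-diol | Oc1cccc(O)c1Br | starting material
2 | 2-bromo-1,3-bis[(trimethylsilyl)oxy]benzene | C[Si](C)(C)Oc1cccc(O[Si](C)(C)C)c1Br | intermediate
3 | lithium 3-[(trimethylsilyl)oxy]-2-(trimethylsilyl)phenolate | [Li+].[O-]c1cccc(O[Si](C)(C)C)c1[Si](C)(C)C | intermediate
4 | 3-[(trimethylsilyl)oxy]-2-(trimethylsilyl)phenyl trifluoromethanesulfonate | C[Si](C)(C)Oc1cccc(OS(=O)(=O)C(F)(F)F)c1[Si](C)(C)C | intermediate
5 | 3-hydroxy-2-(trimethylsilyl)phenyl trifluoromethanesulfonate | Oc1cccc(OS(=O)(=O)C(F)(F)F)c1[Si](C)(C)C | intermediate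
6 | 3-chloro-3-methylbut-1-yne | C#CC(C)(C)Cl | starting material
7 | 3-[(2-methylbut-3-yn-2-yl)oxy]-2-(trimethylsilyl)phenyl trifluoromethanesulfonate | C#CC(C)(C)Oc1cccc(OS(=O)(=O)C(F)(F)F)c1[Si](C)(C)C | intermediate
8 | 3-[(2-methylbut-3-en-2-yl)oxy]-2-(trimethylsilyl)phenyl trifluoromethanesulfonate | C=CC(C)(C)Oc1cccc(OS(=O)(=O)C(F)(F)F)c1[Si](C)(C)C | intermediate
9 | 2-methoxy-4-methylphenol | COc1cc(C)ccc1O | starting material
10 | 2-hydroxy-3-methoxy-5-methylbenzaldehyde | COc1cc(C)cc(C=O)c1O | intermediate
11 | 2,3-dihydroxy-5-methylbenzaldehyde | Oc1cc(C)cc(C=O)c1O | intermediate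
12 | 2-hydroxy-5-methyl-3-{[2-(trimethylsilyl)ethoxy]methoxy}benzaldehyde | C[Si](C)(C)CCOCOc1cc(C)cc(C=O)c1O | intermediate
13 | 2-(hydroxymethyl)-4-methyl-6-{[2-(trimethylsilyl)ethoxy]methoxy}phenol | C[Si](C)(C)CCOCOc1cc(C)cc(CO)c1O | intermediate
14 | 2-({[tert-butyl(dimethyl)silyl]oxy}methyl)-4-methyl-6-{[2-(trimethylsilyl)ethoxy]methoxy}phenol | C[Si](C)(C)CCOCOc1cc(C)cc(CO[Si](C)(C)C(C)(C)C)c1O | intermediate
15 | carbon dioxide | O=C=O | starting material
16 | potassium 2-({[tert-butyl(dimethyl)silyl]oxy}methyl)-4-methyl-6-{[2-(trimethylsilyl)ethoxy]methoxy}phenolate | [K+].[O-]c1c(OCOCC[Si](C)(C)C)cc(C)cc1CO[Si](C)(C)C(C)(C)C | intermediate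
17 | 1,2-didehydro-3-[(2-methylbut-3-en-2-yl)oxy]benzene | C=CC(C)(C)OC1=CC=CC#C1 | intermediate
18 | potassium 2-[2-({[tert-butyl(dimethyl)silyl]oxy}methyl)-4-methyl-6-{[2-(trimethylsilyl)ethoxy]methoxy}phenoxy]-6-[(2-methylbut-3-en-2-yl)oxy]benzoate | [K+].[O-]C(=O)c1c(OC(C)(C)C=C)cccc1Oc1c(OCOCC[Si](C)(C)C)cc(C)cc1CO[Si](C)(C)C(C)(C)C | intermediate
19 | [2-(trimethylsilyl)ethoxy]methyl 2-[2-({[tert-butyl(dimethyl)silyl]oxy}methyl)-4-methyl-6-{[2-(trimethylsilyl)ethoxy]methoxy}phenoxy]-6-[(2-methylbut-3-en-2-yl)oxy]benzoate | C[Si](C)(C)CCOCOC(=O)c1c(OC(C)(C)C=C)cccc1Oc1c(OCOCC[Si](C)(C)C)cc(C)cc1CO[Si](C)(C)C(C)(C)C | intermediate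
20 | [2-(trimethylsilyl)ethoxy]methyl 6-[2-({[tert-butyl(dimethyl)silyl]oxy}methyl)-4-methyl-6-{[2-(trimethylsilyl)ethoxy]methoxy}phenoxy]-2-hydroxy-3-(3-methylbut-2-en-1-yl)benzoate | C[Si](C)(C)CCOCOC(=O)c1c(O)c(CC=C(C)C)ccc1Oc1c(OCOCC[Si](C)(C)C)cc(C)cc1CO[Si](C)(C)C(C)(C)C | intermediate
21 | 2-hydroxy-6-[2-hydroxy-6-(hydroxymethyl)-4-methylphenoxy]-3-(3-methylbut-2-en-1-yl)benzoic acid | CC(C)=CCc1ccc(Oc2c(O)cc(C)cc2CO)c(C(=O)O)c1O | target

## Step count and risk

Total step count: 11 (steps 1–3 for the ring A piece, steps 4–8 for the ring B piece, steps 9–11 after convergence).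
Longest linear sequence: 8 steps (4, 5, 6, 7, 8, 9, 10, 11 from creosol 9); the ring A branch is 6 steps from 1.

Steps least certain to work:

**Step 9 (key step, Proposed new method).** The aryl anion may be protonated faster than it is carboxylated. Alternatively, the phenoxide may be held as its CO2 adduct, which then adds through a carbonyl oxygen and transfers the acyl group (giving an aryl salicylate instead of an ether). Fallback with known chemistry, setting out from 8 and 14 and coming back at 19: plain fluoride-mediated O-arylation without CO2 (CsF, MeCN, rt) gives the protonated diaryl ether tert-butyl(dimethyl){[5-methyl-2-{3-[(2-methylbut-3-en-2-yl)oxy]phenoxy}-3-{[2-(trimethylsilyl)ethoxy]methoxy}phenyl]methoxy}silane F1, which is also the product expected if protonation wins. Directed ortho-lithiation of F1 between its two ring A oxygens (n-BuLi, THF, −78 to −40 °C) gives the aryllithium F2. CO2 converts it into the lithium carboxylate F3, and SEMCl then gives 19.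

**Step 2.** Ether formation at an oxygen flanked by the trimethylsilyl group may be slow, leaving time for base-induced loss of silicon or triflate. Fallback, setting out from 1 and 6 and coming back at 8, which changes the order of events so that the ether is made beside bromine instead of silicon. Mono-etherification of the symmetric diol 1 with 6 (CuCl2·2H2O cat., DBU) gives 2-bromo-3-[(2-methylbut-3-yn-2-yl)oxy]phenol F4; this is statistical in conversion but regiochemically unambiguous. Lindlar semihydrogenation gives 2-bromo-3-[(2-methylbut-3-en-2-yl)oxy]phenol F5. The sequence of step 1 (HMDS; n-BuLi; Tf2O) then passes through the silyl ether {2-bromo-3-[(2-methylbut-3-en-2-yl)oxy]phenoxy}trimethylsilane F6 and the retro-Brook product lithium 3-[(2-methylbut-3-en-2-yl)oxy]-2-(trimethylsilyl)phenolate F7 to 8.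

**Step 6.** Alkylation may not stop at one oxygen, or may occur partly at O2. Fallback, setting out from 11 and coming back at 12: exhaustive alkylation (NaH, SEMCl, excess) gives 5-methyl-2,3-bis{[2-(trimethylsilyl)ethoxy]methoxy}benzaldehyde F8. MgBr2·OEt2 then removes only the SEM group that can chelate magnesium together with the aldehyde oxygen (the one on O2), giving 12.

**Step 10.** On this electron-poor ring the rearrangement may be slow enough for loss of the tertiary allyl group as isoprene, or for migration by way of the ester-bearing carbon to the para position, to compete. Fallback, setting out from 8 and coming back at 21, which moves the sigmatropic step in front of the coupling so that the second ortho position is blocked by silicon instead of by the ester. Heating 8 (PhMe, 110 °C) gives 3-hydroxy-4-(3-methylbut-2-en-1-yl)-2-(trimethylsilyl)phenyl trifluoromethanesulfonate F9. SEMCl and i-Pr2NEt give 4-(3-methylbut-2-en-1-yl)-3-{[2-(trimethylsilyl)ethoxy]methoxy}-2-(trimethylsilyl)phenyl trifluoromethanesulfonate F10. Under the conditions of step 9 with 16 (from 14 and KH), 15 and SEMCl, F10 gives the aryne 1,2-didehydro-4-(3-methylbut-2-en-1-yl)-3-{[2-(trimethylsilyl)ethoxy]methoxy}benzene F11, then the potassium carboxylate F12 and the SEM ester F13. The conditions of step 11 take F13 to 21.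

**Step 11.** The aryl SEM ether may be cleaved incompletely at a temperature the product tolerates, or the phenoxides may be hydroxymethylated by the formaldehyde released. Fallback, setting out from 20 and coming back at 21, in two stages with a Lewis acid in place of fluoride for the aryl ether. TBAF with ethane-1,2-diamine at rt removes only the silyl ether and the SEM ester and gives 2-hydroxy-6-[2-(hydroxymethyl)-4-methyl-6-{[2-(trimethylsilyl)ethoxy]methoxy}phenoxy]-3-(3-methylbut-2-en-1-yl)benzoic acid F14. MgBr2·OEt2 in Et2O/MeNO2 at rt then cleaves the remaining aryl SEM ether by chelation to give 21.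

## Further compounds

F1 | step 9 | tert-butyl(dimethyl){[5-methyl-2-{3-[(2-methylbut-3-en-2-yl)oxy]phenoxy}-3-{[2-(trimethylsilyl)ethoxy]methoxy}phenyl]methoxy}silane | C=CC(C)(C)Oc1cccc(Oc2c(OCOCC[Si](C)(C)C)cc(C)cc2CO[Si](C)(C)C(C)(C)C)c1
F2 | step 9 | {2-[2-({[tert-butyl(dimethyl)silyl]oxy}methyl)-4-methyl-6-{[2-(trimethylsilyl)ethoxy]methoxy}phenoxy]-6-[(2-methylbut-3-en-2-yl)oxy]phenyl}lithium | [Li]c1c(OC(C)(C)C=C)cccc1Oc1c(OCOCC[Si](C)(C)C)cc(C)cc1CO[Si](C)(C)C(C)(C)C
F3 | step 9 | lithium 2-[2-({[tert-butyl(dimethyl)silyl]oxy}methyl)-4-methyl-6-{[2-(trimethylsilyl)ethoxy]methoxy}phenoxy]-6-[(2-methylbut-3-en-2-yl)oxy]benzoate | [Li+].[O-]C(=O)c1c(OC(C)(C)C=C)cccc1Oc1c(OCOCC[Si](C)(C)C)cc(C)cc1CO[Si](C)(C)C(C)(C)C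
F4 | step 2 | 2-bromo-3-[(2-methylbut-3-yn-2-yl)oxy]phenol | C#CC(C)(C)Oc1cccc(O)c1Br
F5 | step 2 | 2-bromo-3-[(2-methylbut-3-en-2-yl)oxy]phenol | C=CC(C)(C)Oc1cccc(O)c1Br
F6 | step 2 | {2-bromo-3-[(2-methylbut-3-en-2-yl)oxy]phenoxy}trimethylsilane | C=CC(C)(C)Oc1cccc(O[Si](C)(C)C)c1Br
F7 | step 2 | lithium 3-[(2-methylbut-3-en-2-yl)oxy]-2-(trimethylsilyl)phenolate | [Li+].[O-]c1cccc(OC(C)(C)C=C)c1[Si](C)(C)C
F8 | step 6 | 5-methyl-2,3-bis{[2-(trimethylsilyl)ethoxy]methoxy}benzaldehyde | C[Si](C)(C)CCOCOc1cc(C)cc(C=O)c1OCOCC[Si](C)(C)C
F9 | step 10 | 3-hydroxy-4-(3-methylbut-2-en-1-yl)-2-(trimethylsilyl)phenyl trifluoromethanesulfonate | CC(C)=CCc1ccc(OS(=O)(=O)C(F)(F)F)c([Si](C)(C)C)c1O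
F10 | step 10 | 4-(3-methylbut-2-en-1-yl)-3-{[2-(trimethylsilyl)ethoxy]methoxy}-2-(trimethylsilyl)phenyl trifluoromethanesulfonate | CC(C)=CCc1ccc(OS(=O)(=O)C(F)(F)F)c([Si](C)(C)C)c1OCOCC[Si](C)(C)C
F11 | step 10 | 1,2-didehydro-4-(3-methylbut-2-en-1-yl)-3-{[2-(trimethylsilyl)ethoxy]methoxy}benzene | CC(C)=CCC1=C(OCOCC[Si](C)(C)C)C#CC=C1
F12 | step 10 | potassium 6-[2-({[tert-butyl(dimethyl)silyl]oxy}methyl)-4-methyl-6-{[2-(trimethylsilyl)ethoxy]methoxy}phenoxy]-3-(3-methylbut-2-en-1-yl)-2-{[2-(trimethylsilyl)ethoxy]methoxy}benzoate | [K+].[O-]C(=O)c1c(OCOCC[Si](C)(C)C)c(CC=C(C)C)ccc1Oc1c(OCOCC[Si](C)(C)C)cc(C)cc1CO[Si](C)(C)C(C)(C)C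
F13 | step 10 | [2-(trimethylsilyl)ethoxy]methyl 6-[2-({[tert-butyl(dimethyl)silyl]oxy}methyl)-4-methyl-6-{[2-(trimethylsilyl)ethoxy]methoxy}phenoxy]-3-(3-methylbut-2-en-1-yl)-2-{[2-(trimethylsilyl)ethoxy]methoxy}benzoate | C[Si](C)(C)CCOCOC(=O)c1c(OCOCC[Si](C)(C)C)c(CC=C(C)C)ccc1Oc1c(OCOCC[Si](C)(C)C)cc(C)cc1CO[Si](C)(C)C(C)(C)C
F14 | step 11 | 2-hydroxy-6-[2-(hydroxymethyl)-4-methyl-6-{[2-(trimethylsilyl)ethoxy]methoxy}phenoxy]-3-(3-methylbut-2-en-1-yl)benzoic acid | CC(C)=CCc1ccc(Oc2c(OCOCC[Si](C)(C)C)cc(C)cc2CO)c(C(=O)O)c1O
A1 | alternative 1 | methyl 6-bromo-2-(methoxymethoxy)-3-(3-methylbut-2-en-1-yl)benzoate | COC(=O)c1c(Br)ccc(CC=C(C)C)c1OCOC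
A2 | alternative 1 | methyl 6-[2-({[tert-butyl(dimethyl)silyl]oxy}methyl)-4-methyl-6-{[2-(trimethylsilyl)ethoxy]methoxy}phenoxy]-2-(methoxymethoxy)-3-(3-methylbut-2-en-1-yl)benzoate | COC(=O)c1c(OCOC)c(CC=C(C)C)ccc1Oc1c(OCOCC[Si](C)(C)C)cc(C)cc1CO[Si](C)(C)C(C)(C)C
A3 | alternative 2 | [2-hydroxy-3-(methoxymethoxy)-5-methylphenyl]methyl 6-fluoro-2-(methoxymethoxy)-3-(3-methylbut-2-en-1-yl)benzoate | COCOc1cc(C)cc(COC(=O)c2c(F)ccc(CC=C(C)C)c2OCOC)c1O
A4 | alternative 2 | 4,11-bis(methoxymethoxy)-9-methyl-3-(3-methylbut-2-en-1-yl)-5H,7H-dibenzo[b,g][1,5]dioxocin-5-one | COCOc1cc(C)cc2c1Oc1ccc(CC=C(C)C)c(OCOC)c1C(=O)OC2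
A5 | alternative 3 | methyl 3-[2-({[tert-butyl(dimethyl)silyl]oxy}methyl)-4-methyl-6-{[2-(trimethylsilyl)ethoxy]methoxy}phenoxy]prop-2-ynoate | COC(=O)C#COc1c(OCOCC[Si](C)(C)C)cc(C)cc1CO[Si](C)(C)C(C)(C)C
A6 | alternative 3 | {[1-methoxy-2-(3-methylbut-2-en-1-yl)buta-1,3-dien-1-yl]oxy}trimethylsilane | COC(O[Si](C)(C)C)=C(CC=C(C)C)C=C
A7 | alternative 3 | methyl 6-[2-({[tert-butyl(dimethyl)silyl]oxy}methyl)-4-methyl-6-{[2-(trimethylsilyl)ethoxy]methoxy}phenoxy]-2-hydroxy-3-(3-methylbut-2-en-1-yl)benzoate | COC(=O)c1c(O)c(CC=C(C)C)ccc1Oc1c(OCOCC[Si](C)(C)C)cc(C)cc1CO[Si](C)(C)C(C)(C)C
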